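The 4 questions on this flask hang on one account: how far its L can go. I assume one L per molecule of product, so the charged [L] over the charged [E] + [X] is 110 %. I call this the L budget, the most product L can pay for, in percent of E and X together.

in all of them: E 0.062 M; X 0.062 M; Q 1.5 mM

|  | L | remark | time |
|---|---|---|---|
| noon | 0.136 M | the very flask that is asked about, followed so far |  |
| summer | 0.20 M | run made earlier |  |
| flask | 0.136 M |  | 10 h |

- noon (time / h: G / %): 0.667: 56.4; 2.00: 61.5; 4.00: 61.6; 5.00: 60.8; 8.00: 61.8; 10.0: 60.7
- summer (time / min: G / %): 4.00: 43.2; 12.0: 51.1; 20.0: 53.7; 30.0: 54.5; 50.0: 56.6; 60.0: 56.4

(readings scatter by 1 percentage point)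

- epsilon: at 10 h add Q, 100 % of the amount charged, then wait 5.0 h
- beta: at 10 h take out 90 % of the G then present, then wait 5.0 h
- zeta: at 10 h add L, 100 % of the amount charged, then wait 5.0 h
- gamma: change nothing and wait 5.0 h more

- Q is single-handed; E and X are mirror images of each other, charged as a racemate, each of them at the stated concentration
- removed G is counted in
- additions bring no volume worth counting

1. G, in percent of the E and X together first charged, at 10 h
2. the option that brings most further G ("none" if no option brings more than 2 percentage points) (epsilon / beta / zeta / gamma / none)
3. G present, with what was taken out counted in, in percent of the E and X together first charged, after epsilon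
4. G present, with what was taken out counted in, in percent of the E and X together first charged, after gamma

For the first instants I have the summer run, which has more L than noon. As read, G gains 0.108 /min of the charge up to 4.00 min, then 0.00987 /min up to 12.0 min, far less. At 12.0 min the summer run reads 51.1 %, close to the 50.0 % that E held at the charge. In the middle, the noon flask reads 56.4 % at 0.667 h, more than E held, so X is feeding G too, though slowly. At the end, from 2.00 h to 10.0 h, the noon readings stay between 60.7 % and 61.8 %, with a scatter of 1 percentage point, so within that scatter they show no further rise of G. What matters now is which supply ended the rise.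

The noon flask holds more L than E and X together, so L can pay for a full conversion, and I expect nothing from zeta. The readings of G do not show me how much E and X remain, so I leave epsilon open.

The forecast gives 61.3 % now and 61.3 % after gamma, and it picks epsilon, expecting 70 %, on the ground that “A flat plateau well short of 100 % points to Q dying”.

The flask gives 61.4 % now and 61.5 % after gamma. Epsilon reaches 62.3 %, a gain of 0.81 points, under the 2 points mark, so the best choice is none.

    L + Q + X → Q + Z (k = 790 /M²/min)
    L + Q + E → Q + G (k = 2370 /M²/min)
    E ⇌ X (k = 0.0224 /min)
    L + Q → J (k = 0.456 /M/min)

With the other concentrations held at their charge, the step of E halves L in 0.052 h and the step of X in 0.16 h, both shorter than the relaxation half-life of E and X, 0.258 h. At 10.0 h the flask holds G 61.4 % and Z, the product of X, 37.3 %, together 98.7 % against the budget of 110 %; Q is low at 1.45 % of its charge, but E and X stand at 0.603 % and 0.610 %. A neighbouring flask has less L, 0.082 M, so its budget is 66.1 % and L is the limiting reagent. Computed, its G 44.7 % and Z 21.2 % sum to 65.9 %, with 0 % of L and 34 % of E left.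

The data are simulated with constants of no real substance.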